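**Plan**

Numbering kept for every intermediate: spiro[4.5]decane C1 (bears the side chain), C2, C3, C4 (methyl), C5 (spiro), C6H2, C7 (carbinol), C8 (methyl), C9 (=CH), C10H2; side chain C1′ (CH2OAc), C2′ (methyl), C3′–C5′, C6′ (methine on C1), C7′ (its methyl).
Enabling feature: in the six-membered ring, C5 is followed by C10H2–C9H=C8(CH3)–C7(O), a reduced 2-methylanisole one hydrogen shift away from C5=C10–C9H2. The hydrogen that shift needs sits on C6′, next to the C5–C1 bond, so the cyclopentane opens by a retro-ene reaction to a Birch-type 1,4-diene and a C1=C6′ alkene.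
Cuts, backwards: C7–H (enone), acetate, C7′ methyl back to an activating ester, C5–C1 with C6′–H (ene), C6′–C5′ (sp3–sp2 coupling), C1=C6′ (olefination), ring back to the arene, C4–aryl.
Forward: the six-membered ring is the arene from the start; arylation, Birch reduction, oxidation and iodo-olefination give the ring half, an auxiliary alkylation gives the chain half, a Suzuki coupling joins them, and the cyclopentane closes last (step 9). The ester is then reduced to the methyl group, the enone is unmasked, acetylated and reduced.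
Stereochemistry: C4 from the catalytic arylation, C2′ from the auxiliary, C5, C1 and C6′ together from the ene event (relayed from C4 and the alkene geometry), C7 from the oxazaborolidine reduction.

Key step: step 9

Assumption: in step 1 the (S)-ligand/(E)-alkenol pairing is taken to give the 4S aldehyde (insertion model with the alkene cis to the oxazoline and the substituent on the palladium-bound carbon turned away from the tert-butyl group); E and Z alkenols give opposite enantiomers with one ligand, so (Z)-pent-3-en-1-ol would be used instead if the sense proved opposite.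

**Route**

Step 1
Reactants: 1 (3-methoxy-4-methylphenyl)boronic acid; 2 (E)-pent-3-en-1-ol
Product: 4 (S)-4-(3-methoxy-4-methylphenyl)pentan-1-ol, via aldehyde 3 (not isolated)
Conditions: Pd(MeCN)2(OTs)2 (6 mol %), Cu(OTf)2 (6 mol %), (S)-4-tert-butyl-2-[5-(trifluoromethyl)pyridin-2-yl]-4,5-dihydrooxazole (13 mol %), 3 Å MS, O2 (1 atm), DMF, rt; then NaBH4, MeOH, 0 °C
Reagents that add atoms: none
Why: Enantioselective redox-relay oxidative Heck arylation, in which aryl-palladium should add with the aryl group at the alkene carbon remote from the hydroxyl and palladium then walks to the carbinol carbon and leaves as aldehyde 3, reduced in the same flask; C4 is set in the migratory insertion by the chiral pyridine-oxazoline ligand.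

Step 2
Reactants: 4 (S)-4-(3-methoxy-4-methylphenyl)pentan-1-ol
Product: 5 (S)-4-(5-methoxy-4-methylcyclohexa-1,4-dien-1-yl)pentan-1-ol
Conditions: Li, NH3 (l), THF, t-BuOH, −78 to −33 °C; NH4Cl
Reagents that add atoms: none
Why: Birch reduction, in which methoxy, methyl and alkyl groups all stay on sp2 carbons, so the 2,5-dihydroanisole with the second alkene at the side-chain carbon should form regioselectively, and the benzylic stereocenter is not touched.

Step 3
Reactants: 5 (S)-4-(5-methoxy-4-methylcyclohexa-1,4-dien-1-yl)pentan-1-ol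
Product: 6 (S)-4-(5-methoxy-4-methylcyclohexa-1,4-dien-1-yl)pentanal
Conditions: SO3·pyridine, DMSO, i-Pr2NEt, CH2Cl2, 0 °C
Reagents that add atoms: none
Why: Parikh–Doering oxidation, whose basic, non-acidic medium should leave the methyl enol ether and the skipped diene intact.

Step 4
Reactants: 6 (S)-4-(5-methoxy-4-methylcyclohexa-1,4-dien-1-yl)pentanal
Product: 7 ethyl (2Z,6S)-2-iodo-6-(5-methoxy-4-methylcyclohexa-1,4-dien-1-yl)hept-2-enoate
Conditions: Ph3P=CHCO2Et, N-iodosuccinimide, CH2Cl2, −20 °C; then K2CO3, 6, −20 °C to rt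
Reagents that add atoms: ethyl (triphenyl-λ5-phosphanylidene)acetate CCOC(=O)C=P(c1ccccc1)(c1ccccc1)c1ccccc1; N-iodosuccinimide O=C1CCC(=O)N1I
Why: Wittig olefination with the α-iodo stabilized ylide made in the flask should give mainly the Z iodoacrylate (iodine cis to the chain, ester trans), as is usual for α-halo stabilized ylides, and the electrophilic iodine source is consumed before the diene aldehyde is added.

Step 5
Reactants: 8 (R)-4-benzyl-3-propanoyloxazolidin-2-one
Product: 9 (R)-4-benzyl-3-[(S)-2-methylpent-4-enoyl]oxazolidin-2-one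
Conditions: NaN(SiMe3)2, THF, −78 °C; allyl iodide, −78 to −45 °C
Reagents that add atoms: allyl iodide C=CCI
Why: Evans alkylation, in which the chelated Z enolate is allylated on the face opposite the benzyl group of the R auxiliary, which sets the 2S methyl center (the later C2′).

Step 6
Reactants: 9 (R)-4-benzyl-3-[(S)-2-methylpent-4-enoyl]oxazolidin-2-one
Product: 10 (S)-2-methylpent-4-en-1-ol
Conditions: LiBH4, MeOH (1 equiv), THF, 0 °C
Reagents that add atoms: none
Why: Reductive cleavage of the imide with LiBH4 should give the primary alcohol and the recoverable auxiliary without touching the α-stereocenter or the alkene.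

Step 7
Reactants: 10 (S)-2-methylpent-4-en-1-ol
Product: 11 tert-butyldimethyl{[(2S)-2-methylpent-4-en-1-yl]oxy}silane
Conditions: TBSCl, imidazole, CH2Cl2, rt
Reagents that add atoms: tert-butyldimethylsilyl chloride CC(C)(C)[Si](C)(C)Cl
Why: Standard silylation gives a primary silyl ether that withstands the coupling, heat and hydride steps and is removed by the acid that later unmasks the enone.

Step 8
Reactants: 11 tert-butyldimethyl{[(2S)-2-methylpent-4-en-1-yl]oxy}silane; 7 ethyl (2Z,6S)-2-iodo-6-(5-methoxy-4-methylcyclohexa-1,4-dien-1-yl)hept-2-enoate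
Product: 13 ethyl (2E,6S)-2-[(4S)-5-[(tert-butyldimethylsilyl)oxy]-4-methylpentyl]-6-(5-methoxy-4-methylcyclohexa-1,4-dien-1-yl)hept-2-enoate, via B-alkyl borane 12 (not isolated)
Conditions: 9-BBN, THF, rt; then 7, Pd(dppf)Cl2 (5 mol %), AsPh3 (5 mol %), Cs2CO3, DMF/THF/H2O, rt
Reagents that add atoms: none
Why: B-alkyl Suzuki–Miyaura coupling, in which anti-Markovnikov hydroboration of the terminal alkene and sp3–sp2 coupling with retention of the iodoalkene geometry should place C5′ cis to C2 (the E enoate); the borane is formed before the diene is added, so the ring alkenes are not hydroborated.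

Step 9
Reactants: 13 ethyl (2E,6S)-2-[(4S)-5-[(tert-butyldimethylsilyl)oxy]-4-methylpentyl]-6-(5-methoxy-4-methylcyclohexa-1,4-dien-1-yl)hept-2-enoate
Product: 14 ethyl (2R,6S)-7-[(tert-butyldimethylsilyl)oxy]-2-[(1R,4S,5S)-7-methoxy-4,8-dimethylspiro[4.5]deca-7,9-dien-1-yl]-6-methylheptanoate
Conditions: toluene (0.01 M, degassed), BHT (cat.), K2CO3 (solid, trace), sealed tube, 210 °C
Reagents that add atoms: none
Why: A concerted intramolecular Alder-ene reaction of the 1,6-diene (type 1) is expected, in which C5 of the ring alkene C5=C10 bonds to C1, the β-carbon of the enoate, while the bis-allylic hydrogen on C9 passes suprafacially to the α-carbon C6′ and the double bond moves to C10=C9, into conjugation with the enol ether. The closest known reaction type is the thermal ene cyclization of 1-(hex-5-en-2-yl)cyclohexenes to spiro[4.5]dec-6-enes; here the ester-activated enophile and the weak doubly allylic C–H should lower the temperature needed. The cyclopentane closes as a five-membered ring through a cis-fused bicyclo[3.3.0]-type transition state (three-atom tether C2–C3–C4 between ene terminus and enophile), whereas closure of a six-membered ring through C10 (type 2, hydrogen from C6) would need a bridged array. The six-atom ene array forces the C1–C6′ bond and the C5–C10 bond to be cis on the new ring, which fixes C1 relative to C5, and syn delivery of C5 and hydrogen across the E alkene, in which C2 and C5′ are cis and the ester lies endo over the diene, fixes C6′ as R. The absolute sense comes from C4, whose methyl should sit pseudo-equatorial on the convex face, away from the enophile whose exo C5′ chain covers the concave side, so that the methyl ends trans to the C1 substituent and cis to C6; this face selection is the selectivity the step needs. A 1,5-hydrogen shift in the product would only give the isomeric 6,8-dienol ether, which hydrolyzes to the same enone in step 13, and the quaternary C5 blocks aromatization of the product.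

Step 10
Reactants: 14 ethyl (2R,6S)-7-[(tert-butyldimethylsilyl)oxy]-2-[(1R,4S,5S)-7-methoxy-4,8-dimethylspiro[4.5]deca-7,9-dien-1-yl]-6-methylheptanoate
Product: 15 (2R,6S)-7-[(tert-butyldimethylsilyl)oxy]-2-[(1R,4S,5S)-7-methoxy-4,8-dimethylspiro[4.5]deca-7,9-dien-1-yl]-6-methylheptan-1-ol
Conditions: LiAlH4, Et2O, 0 °C
Reagents that add atoms: none
Why: Hydride reduction of the ester to the primary alcohol is fast at 0 °C, which should leave no time for base epimerization at C6′, and the dienol ether and silyl ether are inert to hydride.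

Step 11
Reactants: 15 (2R,6S)-7-[(tert-butyldimethylsilyl)oxy]-2-[(1R,4S,5S)-7-methoxy-4,8-dimethylspiro[4.5]deca-7,9-dien-1-yl]-6-methylheptan-1-ol
Product: 16 (2R,6S)-7-[(tert-butyldimethylsilyl)oxy]-2-[(1R,4S,5S)-7-methoxy-4,8-dimethylspiro[4.5]deca-7,9-dien-1-yl]-6-methylheptyl 4-methylbenzenesulfonate
Conditions: TsCl, Et3N, DMAP (cat.), CH2Cl2, 0 °C to rt
Reagents that add atoms: p-toluenesulfonyl chloride Cc1ccc(cc1)S(Cl)(=O)=O
Why: Sulfonylation of the only free hydroxyl in an amine-buffered medium should keep the acid-sensitive dienol ether intact.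

Step 12
Reactants: 16 (2R,6S)-7-[(tert-butyldimethylsilyl)oxy]-2-[(1R,4S,5S)-7-methoxy-4,8-dimethylspiro[4.5]deca-7,9-dien-1-yl]-6-methylheptyl 4-methylbenzenesulfonate
Product: 17 tert-butyl{[(2S,6R)-6-[(1R,4S,5S)-7-methoxy-4,8-dimethylspiro[4.5]deca-7,9-dien-1-yl]-2-methylheptyl]oxy}dimethylsilane
Conditions: LiEt3BH, THF, 0 °C to rt
Reagents that add atoms: none
Why: SN2 hydride displacement of the β-branched primary tosylate by LiEt3BH turns the spent activating group into the C7′ methyl without touching a stereocenter.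

Step 13
Reactants: 17 tert-butyl{[(2S,6R)-6-[(1R,4S,5S)-7-methoxy-4,8-dimethylspiro[4.5]deca-7,9-dien-1-yl]-2-methylheptyl]oxy}dimethylsilane
Product: 18 (1R,4S,5S)-1-[(2R,6S)-7-hydroxy-6-methylheptan-2-yl]-4,8-dimethylspiro[4.5]dec-8-en-7-one
Conditions: 1 M HCl, THF, rt
Reagents that add atoms: water O
Why: Aqueous acid should protonate the dienol ether at its terminus C10, hydrolyze the oxocarbenium ion to the conjugated 8-en-7-one (any β,γ-isomer moves into conjugation under the same acid) and cleave the primary silyl ether in the same operation.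

Step 14
Reactants: 18 (1R,4S,5S)-1-[(2R,6S)-7-hydroxy-6-methylheptan-2-yl]-4,8-dimethylspiro[4.5]dec-8-en-7-one
Product: 19 [(2S,6R)-6-[(1R,4S,5S)-4,8-dimethyl-7-oxospiro[4.5]dec-8-en-1-yl]-2-methylheptyl] acetate
Conditions: Ac2O, pyridine, DMAP (cat.), CH2Cl2, 0 °C
Reagents that add atoms: acetic anhydride CC(=O)OC(C)=O
Why: Acetylation of the only hydroxyl while C7 is still a ketone avoids any need to tell a primary from a secondary alcohol later.

Step 15
Reactants: 19 [(2S,6R)-6-[(1R,4S,5S)-4,8-dimethyl-7-oxospiro[4.5]dec-8-en-1-yl]-2-methylheptyl] acetate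
Product: 20 [(2S,6R)-6-[(1R,4S,5S,7S)-7-hydroxy-4,8-dimethylspiro[4.5]dec-8-en-1-yl]-2-methylheptyl] acetate
Conditions: (R)-1-methyl-3,3-diphenyltetrahydro-1H,3H-pyrrolo[1,2-c][1,3,2]oxazaborole (0.2 equiv), catecholborane, toluene, −78 °C
Reagents that add atoms: none
Why: Corey–Bakshi–Shibata 1,2-reduction under reagent control, in which the α-methyl alkenyl side (C8) acts as the large group and C6H2 as the small one, so the R catalyst should deliver the 7S allylic alcohol (as the S catalyst gives (R)-cyclohex-2-enol), and catecholborane at −78 °C spares the acetate and the alkene.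

**Compound list**

1 | (3-methoxy-4-methylphenyl)boronic acid | COc1cc(B(O)O)ccc1C | starting material
2 | (E)-pent-3-en-1-ol | C/C=C/CCO | starting material
3 | (S)-4-(3-methoxy-4-methylphenyl)pentanal | O=CCC[C@H](C)c1ccc(C)c(OC)c1 | intermediate (not isolated)
4 | (S)-4-(3-methoxy-4-methylphenyl)pentan-1-ol | OCCC[C@H](C)c1ccc(C)c(OC)c1 | intermediate
5 | (S)-4-(5-methoxy-4-methylcyclohexa-1,4-dien-1-yl)pentan-1-ol | OCCC[C@H](C)C1=CCC(C)=C(OC)C1 | intermediate
6 | (S)-4-(5-methoxy-4-methylcyclohexa-1,4-dien-1-yl)pentanal | O=CCC[C@H](C)C1=CCC(C)=C(OC)C1 | intermediate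
7 | ethyl (2Z,6S)-2-iodo-6-(5-methoxy-4-methylcyclohexa-1,4-dien-1-yl)hept-2-enoate | CCOC(=O)/C(I)=C/CC[C@H](C)C1=CCC(C)=C(OC)C1 | intermediate
8 | (R)-4-benzyl-3-propanoyloxazolidin-2-one | CCC(=O)N1C(=O)OC[C@H]1Cc1ccccc1 | starting material
9 | (R)-4-benzyl-3-[(S)-2-methylpent-4-enoyl]oxazolidin-2-one | C=CC[C@H](C)C(=O)N1C(=O)OC[C@H]1Cc1ccccc1 | intermediate
10 | (S)-2-methylpent-4-en-1-ol | C=CC[C@H](C)CO | intermediate
11 | tert-butyldimethyl{[(2S)-2-methylpent-4-en-1-yl]oxy}silane | C=CC[C@H](C)CO[Si](C)(C)C(C)(C)C | intermediate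
12 | 9-[(4S)-5-[(tert-butyldimethylsilyl)oxy]-4-methylpentyl]-9-borabicyclo[3.3.1]nonane | CC(C)(C)[Si](C)(C)OC[C@@H](C)CCCB1C2CCCC1CCC2 | intermediate (not isolated)
13 | ethyl (2E,6S)-2-[(4S)-5-[(tert-butyldimethylsilyl)oxy]-4-methylpentyl]-6-(5-methoxy-4-methylcyclohexa-1,4-dien-1-yl)hept-2-enoate | CC(C)(C)[Si](C)(C)OC[C@@H](C)CCC/C(C(=O)OCC)=C\CC[C@H](C)C1=CCC(C)=C(OC)C1 | intermediate
14 | ethyl (2R,6S)-7-[(tert-butyldimethylsilyl)oxy]-2-[(1R,4S,5S)-7-methoxy-4,8-dimethylspiro[4.5]deca-7,9-dien-1-yl]-6-methylheptanoate | CC(C)(C)[Si](C)(C)OC[C@@H](C)CCC[C@@H](C(=O)OCC)[C@H]1CC[C@H](C)[C@@]12C=CC(C)=C(OC)C2 | intermediate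
15 | (2R,6S)-7-[(tert-butyldimethylsilyl)oxy]-2-[(1R,4S,5S)-7-methoxy-4,8-dimethylspiro[4.5]deca-7,9-dien-1-yl]-6-methylheptan-1-ol | CC(C)(C)[Si](C)(C)OC[C@@H](C)CCC[C@@H](CO)[C@H]1CC[C@H](C)[C@@]12C=CC(C)=C(OC)C2 | intermediate
16 | (2R,6S)-7-[(tert-butyldimethylsilyl)oxy]-2-[(1R,4S,5S)-7-methoxy-4,8-dimethylspiro[4.5]deca-7,9-dien-1-yl]-6-methylheptyl 4-methylbenzenesulfonate | CC(C)(C)[Si](C)(C)OC[C@@H](C)CCC[C@@H](COS(=O)(=O)c1ccc(C)cc1)[C@H]1CC[C@H](C)[C@@]12C=CC(C)=C(OC)C2 | intermediate
17 | tert-butyl{[(2S,6R)-6-[(1R,4S,5S)-7-methoxy-4,8-dimethylspiro[4.5]deca-7,9-dien-1-yl]-2-methylheptyl]oxy}dimethylsilane | CC(C)(C)[Si](C)(C)OC[C@@H](C)CCC[C@@H](C)[C@H]1CC[C@H](C)[C@@]12C=CC(C)=C(OC)C2 | intermediate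
18 | (1R,4S,5S)-1-[(2R,6S)-7-hydroxy-6-methylheptan-2-yl]-4,8-dimethylspiro[4.5]dec-8-en-7-one | OC[C@@H](C)CCC[C@@H](C)[C@H]1CC[C@H](C)[C@@]12CC=C(C)C(=O)C2 | intermediate
19 | [(2S,6R)-6-[(1R,4S,5S)-4,8-dimethyl-7-oxospiro[4.5]dec-8-en-1-yl]-2-methylheptyl] acetate | CC(=O)OC[C@@H](C)CCC[C@@H](C)[C@H]1CC[C@H](C)[C@@]12CC=C(C)C(=O)C2 | intermediate
20 | [(2S,6R)-6-[(1R,4S,5S,7S)-7-hydroxy-4,8-dimethylspiro[4.5]dec-8-en-1-yl]-2-methylheptyl] acetate | CC(=O)OC[C@@H](C)CCC[C@@H](C)[C@H]1CC[C@H](C)[C@@]12CC=C(C)[C@@H](O)C2 | target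

**Totals**

Total step count: 15. Longest linear sequence: 12 steps (steps 1–4, then 8–15); the chain branch (steps 5–7) joins at step 8.

**Steps most likely to fail, with fallbacks**

Step 9. The hydrogen transfer may be too slow at temperatures the dihydroanisole tolerates, so that loss of hydrogen to the arene, closure of the six-membered ring through C10 (type 2), or poor discrimination of the two faces of the ring alkene by the C4 methyl could take over. The fallback changes the activating helper from ester to aldehyde and sets out from 13. DIBAL-H (CH2Cl2, −78 °C) should give the allylic alcohol (2E,6S)-2-[(4S)-5-[(tert-butyldimethylsilyl)oxy]-4-methylpentyl]-6-(5-methoxy-4-methylcyclohexa-1,4-dien-1-yl)hept-2-en-1-ol F1. Parikh–Doering oxidation then gives the enal (2E,6S)-2-[(4S)-5-[(tert-butyldimethylsilyl)oxy]-4-methylpentyl]-6-(5-methoxy-4-methylcyclohexa-1,4-dien-1-yl)hept-2-enal F2, a stronger enophile of the same geometry. It should undergo the same ene closure near 150 °C, through a tighter transition state, to the aldehyde (2R,6S)-7-[(tert-butyldimethylsilyl)oxy]-2-[(1R,4S,5S)-7-methoxy-4,8-dimethylspiro[4.5]deca-7,9-dien-1-yl]-6-methylheptanal F3. NaBH4 reduces F3 at once, and the route is rejoined at 15.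

Step 1. Aryl delivery to the wrong alkene carbon (site selectivity tends to fall with electron-rich aryl groups), an incomplete chain walk, or low or opposite enantioselection could spoil the arylation. The fallback sets the stereocenter by a conjugate addition and adds the missing carbon afterwards, setting out from 1. Rh(acac)(C2H4)2 with the BINAP enantiomer that delivers the S ester ((R)-BINAP by analogy with acyclic E enones) and ethyl (E)-but-2-enoate in dioxane/water should give ethyl (S)-3-(3-methoxy-4-methylphenyl)butanoate F4. DIBAL-H at −78 °C gives (S)-3-(3-methoxy-4-methylphenyl)butanal F5, and Wittig methylenation (Ph3P=CH2) gives 2-methoxy-1-methyl-4-[(2S)-pent-4-en-2-yl]benzene F6. Hydroboration with 9-BBN and oxidation (NaOH, H2O2) return the route at 4.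

Step 15. Hydride delivery may follow the substrate instead of the catalyst (mismatched pair), giving poor facial selectivity at C7. The fallback uses substrate control followed by inversion and sets out from 19. Luche reduction (NaBH4, CeCl3·7H2O, MeOH, −78 °C) is expected to deliver hydride axially on the face of C1–H and give the epimer [(2S,6R)-6-[(1R,4S,5S,7R)-7-hydroxy-4,8-dimethylspiro[4.5]dec-8-en-1-yl]-2-methylheptyl] acetate F7. Mitsunobu inversion (4-nitrobenzoic acid, PPh3, diisopropyl azodicarboxylate) gives (1R,4S,5S,7S)-1-[(2R,6S)-7-acetoxy-6-methylheptan-2-yl]-4,8-dimethylspiro[4.5]dec-8-en-7-yl 4-nitrobenzoate F8. Selective methanolysis of the nitrobenzoate beside the primary acetate (NaN3, MeOH, 40 °C) arrives at 20.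

**Further compounds**

F1 | step 9 | (2E,6S)-2-[(4S)-5-[(tert-butyldimethylsilyl)oxy]-4-methylpentyl]-6-(5-methoxy-4-methylcyclohexa-1,4-dien-1-yl)hept-2-en-1-ol | CC(C)(C)[Si](C)(C)OC[C@@H](C)CCC/C(CO)=C\CC[C@H](C)C1=CCC(C)=C(OC)C1
F2 | step 9 | (2E,6S)-2-[(4S)-5-[(tert-butyldimethylsilyl)oxy]-4-methylpentyl]-6-(5-methoxy-4-methylcyclohexa-1,4-dien-1-yl)hept-2-enal | CC(C)(C)[Si](C)(C)OC[C@@H](C)CCC/C(C=O)=C\CC[C@H](C)C1=CCC(C)=C(OC)C1
F3 | step 9 | (2R,6S)-7-[(tert-butyldimethylsilyl)oxy]-2-[(1R,4S,5S)-7-methoxy-4,8-dimethylspiro[4.5]deca-7,9-dien-1-yl]-6-methylheptanal | CC(C)(C)[Si](C)(C)OC[C@@H](C)CCC[C@@H](C=O)[C@H]1CC[C@H](C)[C@@]12C=CC(C)=C(OC)C2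
F4 | step 1 | ethyl (S)-3-(3-methoxy-4-methylphenyl)butanoate | CCOC(=O)C[C@H](C)c1ccc(C)c(OC)c1
F5 | step 1 | (S)-3-(3-methoxy-4-methylphenyl)butanal | O=CC[C@H](C)c1ccc(C)c(OC)c1
F6 | step 1 | 2-methoxy-1-methyl-4-[(2S)-pent-4-en-2-yl]benzene | C=CC[C@H](C)c1ccc(C)c(OC)c1
F7 | step 15 | [(2S,6R)-6-[(1R,4S,5S,7R)-7-hydroxy-4,8-dimethylspiro[4.5]dec-8-en-1-yl]-2-methylheptyl] acetate | CC(=O)OC[C@@H](C)CCC[C@@H](C)[C@H]1CC[C@H](C)[C@@]12CC=C(C)[C@H](O)C2
F8 | step 15 | (1R,4S,5S,7S)-1-[(2R,6S)-7-acetoxy-6-methylheptan-2-yl]-4,8-dimethylspiro[4.5]dec-8-en-7-yl 4-nitrobenzoate | CC(=O)OC[C@@H](C)CCC[C@@H](C)[C@H]1CC[C@H](C)[C@@]12CC=C(C)[C@@H](OC(=O)c3ccc(cc3)[N+](=O)[O-])C2
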